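**Retrosynthetic overview**
1. Target 31 ⇐ silyl ether 30 ⇐ allylic bromide 25 + furan-3-ylmethylmagnesium chloride 29 (C10–C11 bond of the side chain; the furan ring is bought intact).
2. 25 ⇐ enoate 20 by redox adjustment (global hydride reduction, re-oxidation to enal and lactone, 1,2-reduction, bromination).
3. Key disconnection, C6–C7 of the side chain: enantioselective vinylogous Mukaiyama aldol of enal 14 with silyl dienolate 17 (from ethyl 3-methylbut-2-enoate), which sets C6 (S) and the 8E olefin together.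
4. Enal 14 ⇐ (2E,6E)-farnesol: terminal isopropylidene excised, Shi epoxidation of the 6,7-olefin, then acid-induced 5-exo lactonisation with inversion sets the (1R)-carbinol and the (5S)-lactone carbon.
5. Ring order: the γ-lactone is closed first (step 9), opened in step 16 and re-closed in step 17; no other ring is built.

Assumption: reagents are identified by name and SMILES in their steps, and only substrates, fragment starting materials, in-flask intermediates and products carry numbers.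
Assumption: C10 of compounds 3–6 is racemic and is left undefined because it is excised in step 5.

**Route**

Step 1
Reactants: 1 (2E,6E)-farnesol
Product: 2 (2E,6E)-farnesyl acetate
Conditions: Ac2O, pyridine, DMAP (cat.), CH2Cl2, 0 °C to rt
Reagents that add atoms: acetic anhydride, CC(=O)OC(C)=O
Why: DMAP-catalysed O-acylation, which also deactivates the 2,3-olefin toward the electrophilic bromination that follows.

Step 2
Reactants: 2 (2E,6E)-farnesyl acetate
Product: 3 (2E,6E)-10-bromo-11-hydroxy-3,7,11-trimethyldodeca-2,6-dien-1-yl acetate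
Conditions: NBS (1.1 equiv), THF/H2O, 0 °C
Reagents that add atoms: N-bromosuccinimide, O=C1CCC(=O)N1Br; water, O
Why: van Tamelen terminal bromohydrin formation, in which the coiled polyene in aqueous THF exposes only the terminal olefin and Markovnikov attack of water gives the tertiary alcohol.

Step 3
Reactants: 3 (2E,6E)-10-bromo-11-hydroxy-3,7,11-trimethyldodeca-2,6-dien-1-yl acetate
Product: 4 (2E,6E)-10,11-epoxy-3,7,11-trimethyldodeca-2,6-dien-1-ol
Conditions: K2CO3 (3 equiv), MeOH, rt, 12 h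
Reagents that add atoms: none
Why: Intramolecular Williamson closure of the bromohydrin to the epoxide, with concomitant base-catalysed methanolysis of the acetate.

Step 4
Reactants: 4 (2E,6E)-10,11-epoxy-3,7,11-trimethyldodeca-2,6-dien-1-ol
Product: 5 (2E,6E)-10,11-epoxy-3,7,11-trimethyldodeca-2,6-dien-1-yl acetate
Conditions: Ac2O, pyridine, DMAP (cat.), CH2Cl2, 0 °C to rt
Reagents that add atoms: acetic anhydride, CC(=O)OC(C)=O
Why: Re-acylation restores the electron-withdrawing ester that keeps the allylic olefin unreactive in steps 5 to 9.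

Step 5
Reactants: 5 (2E,6E)-10,11-epoxy-3,7,11-trimethyldodeca-2,6-dien-1-yl acetate
Product: 7 (2E,6E)-3,7-dimethyl-10-oxodeca-2,6-dien-1-yl acetate, via vicinal diol 6 (not isolated)
Conditions: H5IO6 (1.3 equiv), THF/Et2O, 0 °C
Reagents that add atoms: none
Why: Periodic acid hydrolyses the epoxide at the tertiary carbon and cleaves the resulting glycol (Malaprade cleavage) to the trisnor aldehyde without touching the two trisubstituted olefins.

Step 6
Reactants: 7 (2E,6E)-3,7-dimethyl-10-oxodeca-2,6-dien-1-yl acetate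
Product: 8 (4E,8E)-10-acetoxy-4,8-dimethyldeca-4,8-dienoic acid
Conditions: NaClO2, NaH2PO4, 2-methylbut-2-ene (excess), t-BuOH/H2O, rt
Reagents that add atoms: sodium chlorite, [Na+].[O-]Cl=O
Why: Pinnick oxidation, in which chlorite oxidises only the aldehyde and the alkene scavenger removes HOCl so the olefins survive.

Step 7
Reactants: 8 (4E,8E)-10-acetoxy-4,8-dimethyldeca-4,8-dienoic acid
Product: 9 methyl (4E,8E)-10-acetoxy-4,8-dimethyldeca-4,8-dienoate
Conditions: MeI, K2CO3, DMF, rt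
Reagents that add atoms: iodomethane, CI
Why: SN2 O-alkylation of the carboxylate under conditions that leave the allylic acetate intact.

Step 8
Reactants: 9 methyl (4E,8E)-10-acetoxy-4,8-dimethyldeca-4,8-dienoate
Product: 10 methyl 3-[(2R,3R)-3-[(3E)-5-acetoxy-3-methylpent-3-en-1-yl]-2-methyloxiran-2-yl]propanoate
Conditions: Shi ketone from D-fructose (1,2:4,5-di-O-isopropylidene-β-D-erythro-2,3-hexodiulo-2,6-pyranose, 0.3 equiv), KHSO5 (as 2KHSO5·KHSO4·K2SO4, 1.4 equiv), K2CO3, Bu4NHSO4 (cat.), Na2B4O7/Na2H2EDTA buffer, MeCN/CH2(OMe)2/H2O, 0 °C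
Reagents that add atoms: potassium peroxymonosulfate, [K+].[O-]S(=O)(=O)OO
Why: Shi asymmetric epoxidation, in which the chiral dioxirane attacks the electron-rich isolated olefin rather than the acetate-deactivated one and its spiro transition state gives the (2R,3R)-epoxide of this E-trisubstituted olefin.

Step 9
Reactants: 10 methyl 3-[(2R,3R)-3-[(3E)-5-acetoxy-3-methylpent-3-en-1-yl]-2-methyloxiran-2-yl]propanoate
Product: 11 (5S)-5-[(1R,4E)-6-acetoxy-1-hydroxy-4-methylhex-4-en-1-yl]-5-methyloxolan-2-one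
Conditions: CSA (0.2 equiv), CH2Cl2 containing H2O (2 equiv), 0 °C to rt
Reagents that add atoms: water, O
Why: Acid-catalysed epoxide opening with ester-carbonyl participation (5-exo at the tertiary carbon) inverts that carbon, so the (2R,3R)-epoxide gives the (5S)-lactone carbon next to the untouched (1R)-carbinol, and hydrolysis of the oxocarbenium releases methanol.

Step 10
Reactants: 11 (5S)-5-[(1R,4E)-6-acetoxy-1-hydroxy-4-methylhex-4-en-1-yl]-5-methyloxolan-2-one
Product: 12 (5S)-5-[(1R,4E)-6-acetoxy-1-(tert-butyldimethylsilyloxy)-4-methylhex-4-en-1-yl]-5-methyloxolan-2-one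
Conditions: TBSOTf (1.5 equiv), 2,6-lutidine, CH2Cl2, −78 to 0 °C
Reagents that add atoms: tert-butyldimethylsilyl trifluoromethanesulfonate, CC(C)(C)[Si](C)(C)OS(=O)(=O)C(F)(F)F
Why: Silyl triflate silylation protects the hindered secondary alcohol, the only free hydroxyl, ahead of the later O-methylation and oxidations.

Step 11
Reactants: 12 (5S)-5-[(1R,4E)-6-acetoxy-1-(tert-butyldimethylsilyloxy)-4-methylhex-4-en-1-yl]-5-methyloxolan-2-one
Product: 13 (5S)-5-[(1R,4E)-1-(tert-butyldimethylsilyloxy)-6-hydroxy-4-methylhex-4-en-1-yl]-5-methyloxolan-2-one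
Conditions: K2CO3 (0.3 equiv), MeOH, 0 °C; aq. NH4Cl
Reagents that add atoms: none
Why: Base-catalysed transesterification removes the primary acetate, while the γ,γ-disubstituted γ-lactone is thermodynamically favoured and re-closes if it opens.

Step 12
Reactants: 13 (5S)-5-[(1R,4E)-1-(tert-butyldimethylsilyloxy)-6-hydroxy-4-methylhex-4-en-1-yl]-5-methyloxolan-2-one
Product: 14 (2E,6R)-6-(tert-butyldimethylsilyloxy)-3-methyl-6-[(2S)-2-methyl-5-oxooxolan-2-yl]hex-2-enal
Conditions: MnO2 (15 equiv), CH2Cl2, rt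
Reagents that add atoms: none
Why: Allylic oxidation with MnO2 gives the E-enal without over-oxidation or touching the lactone and silyl ether.

Step 13
Reactants: 15 ethyl 3-methylbut-2-enoate
Product: 17 tert-butyl{[(1Z)-1-ethoxy-3-methylbuta-1,3-dien-1-yl]oxy}dimethylsilane, via lithium dienolate 16 (not isolated)
Conditions: LiN(i-Pr)2 (commercial solution, 1.1 equiv), DMPU, THF, −78 °C; then TBSCl, −78 °C to rt; distillation
Reagents that add atoms: tert-butyldimethylsilyl chloride, CC(C)(C)[Si](C)(C)Cl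
Why: Kinetic γ-deprotonation gives the extended dienolate, which is O-silylated to the silyl dienol ether needed for the vinylogous aldol.

Step 14
Reactants: 14 (2E,6R)-6-(tert-butyldimethylsilyloxy)-3-methyl-6-[(2S)-2-methyl-5-oxooxolan-2-yl]hex-2-enal; 17 tert-butyl{[(1Z)-1-ethoxy-3-methylbuta-1,3-dien-1-yl]oxy}dimethylsilane
Product: 19 ethyl (2E,5S,6E,10R)-10-(tert-butyldimethylsilyloxy)-5-hydroxy-3,7-dimethyl-10-[(2S)-2-methyl-5-oxooxolan-2-yl]deca-2,6-dienoate, via trichlorosilyl aldolate 18 (not isolated)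
Conditions: SiCl4 (1.2 equiv), (S,S)-Denmark bisphosphoramide (two N,N'-dimethyl-1,1'-binaphthyl-2,2'-diamine phosphoramide units on an N,N'-dimethylpentane-1,5-diamine tether, 5 mol%), i-Pr2NEt (10 mol%), 17 (1.2 equiv), CH2Cl2, −78 °C; sat. aq. NaHCO3
Reagents that add atoms: none
Why: Vinylogous Mukaiyama aldol under Lewis-base-activated SiCl4, in which the dienolate reacts only at its γ-carbon and the (S,S)-catalyst (the (R,R) series gives Re-face attack) directs it to the Si face of the enal to set 5S and deliver the 2E enoate.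

Step 15
Reactants: 19 ethyl (2E,5S,6E,10R)-10-(tert-butyldimethylsilyloxy)-5-hydroxy-3,7-dimethyl-10-[(2S)-2-methyl-5-oxooxolan-2-yl]deca-2,6-dienoate
Product: 20 ethyl (2E,5S,6E,10R)-10-(tert-butyldimethylsilyloxy)-5-methoxy-3,7-dimethyl-10-[(2S)-2-methyl-5-oxooxolan-2-yl]deca-2,6-dienoate
Conditions: Me3OBF4 (3 equiv), 1,8-bis(dimethylamino)naphthalene (4 equiv), CH2Cl2, 0 °C to rt
Reagents that add atoms: trimethyloxonium tetrafluoroborate, C[O+](C)C.F[B-](F)(F)F
Why: Meerwein O-methylation under non-basic conditions avoids retro-aldol, elimination and lactone enolisation, and the stereocentre is untouched.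

Step 16
Reactants: 20 ethyl (2E,5S,6E,10R)-10-(tert-butyldimethylsilyloxy)-5-methoxy-3,7-dimethyl-10-[(2S)-2-methyl-5-oxooxolan-2-yl]deca-2,6-dienoate
Product: 21 (2E,5S,6E,10R,11S)-10-(tert-butyldimethylsilyloxy)-5-methoxy-3,7,11-trimethyltetradeca-2,6-diene-1,11,14-triol
Conditions: i-Bu2AlH (8 equiv), CH2Cl2, −78 °C to rt; aq. KNaC4H4O6
Reagents that add atoms: none
Why: Hydride reduction of both carbonyls (1,2-reduction of the enoate, lactone to 1,4-diol) is done deliberately because no hydride distinguishes them, and any residual lactol converges in step 17.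

Step 17
Reactants: 21 (2E,5S,6E,10R,11S)-10-(tert-butyldimethylsilyloxy)-5-methoxy-3,7,11-trimethyltetradeca-2,6-diene-1,11,14-triol
Product: 23 (2E,5S,6E,10R)-10-(tert-butyldimethylsilyloxy)-5-methoxy-3,7-dimethyl-10-[(2S)-2-methyl-5-oxooxolan-2-yl]deca-2,6-dienal, via lactol enal 22 (not isolated)
Conditions: TEMPO (0.2 equiv), PhI(OAc)2 (3.5 equiv), CH2Cl2, rt
Reagents that add atoms: none
Why: Oxoammonium (TEMPO) oxidation takes the allylic alcohol to the enal and the saturated primary alcohol to an aldehyde that is trapped by the tertiary hydroxyl as a lactol and oxidised on to the γ-lactone, with no stereocentre affected.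

Step 18
Reactants: 23 (2E,5S,6E,10R)-10-(tert-butyldimethylsilyloxy)-5-methoxy-3,7-dimethyl-10-[(2S)-2-methyl-5-oxooxolan-2-yl]deca-2,6-dienal
Product: 24 (5S)-5-[(1R,4E,6S,8E)-1-(tert-butyldimethylsilyloxy)-10-hydroxy-6-methoxy-4,8-dimethyldeca-4,8-dien-1-yl]-5-methyloxolan-2-one
Conditions: NaBH4, CeCl3·7H2O, MeOH, −40 °C
Reagents that add atoms: none
Why: Luche reduction gives clean 1,2-reduction of the enal while the γ-lactone is inert to borohydride at this temperature.

Step 19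
Reactants: 24 (5S)-5-[(1R,4E,6S,8E)-1-(tert-butyldimethylsilyloxy)-10-hydroxy-6-methoxy-4,8-dimethyldeca-4,8-dien-1-yl]-5-methyloxolan-2-one
Product: 25 (5S)-5-[(1R,4E,6S,8E)-10-bromo-1-(tert-butyldimethylsilyloxy)-6-methoxy-4,8-dimethyldeca-4,8-dien-1-yl]-5-methyloxolan-2-one
Conditions: CBr4, PPh3, 2,6-lutidine, CH2Cl2, −20 to 0 °C; used at once
Reagents that add atoms: carbon tetrabromide, BrC(Br)(Br)Br
Why: Appel bromination displaces the alkoxyphosphonium by SN2 at the primary allylic carbon without transposition or loss of the E geometry.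

Step 20
Reactants: 26 furan-3-ylmethanol
Product: 28 3-(chloromethyl)furan, via mesylate 27 (not isolated)
Conditions: MsCl, 2,4,6-collidine, LiCl, DMF, 0 °C
Reagents that add atoms: lithium chloride, [Li+].[Cl-]
Why: Collington–Meyers chlorination (mesylation, then chloride displacement in the same flask) under nearly neutral conditions spares the acid-sensitive furan.

Step 21
Reactants: 25 (5S)-5-[(1R,4E,6S,8E)-10-bromo-1-(tert-butyldimethylsilyloxy)-6-methoxy-4,8-dimethyldeca-4,8-dien-1-yl]-5-methyloxolan-2-one; 28 3-(chloromethyl)furan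
Product: 30 (5S)-5-[(1R,4E,6S,8E)-1-(tert-butyldimethylsilyloxy)-11-(furan-3-yl)-6-methoxy-4,8-dimethylundeca-4,8-dien-1-yl]-5-methyloxolan-2-one, via furan-3-ylmethylmagnesium chloride 29 (not isolated)
Conditions: 28, Mg, THF, rt (slow addition); then the Grignard solution (1.4 equiv) added dropwise to 25 and Li2CuCl4 (5 mol%), THF, −78 to −30 °C; aq. NH4Cl
Reagents that add atoms: none
Why: Kochi-type copper-catalysed Grignard cross-coupling at the primary allylic bromide goes SN2 with retention of the E olefin and is much faster at low temperature than addition to the lactone.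

Step 22
Reactants: 30 (5S)-5-[(1R,4E,6S,8E)-1-(tert-butyldimethylsilyloxy)-11-(furan-3-yl)-6-methoxy-4,8-dimethylundeca-4,8-dien-1-yl]-5-methyloxolan-2-one
Product: 31 (5S)-5-[(1R,4E,6S,8E)-11-(furan-3-yl)-1-hydroxy-6-methoxy-4,8-dimethylundeca-4,8-dien-1-yl]-5-methyloxolan-2-one
Conditions: HF·pyridine, pyridine, THF, 0 °C to rt
Reagents that add atoms: none
Why: Buffered fluoride desilylation frees the secondary alcohol without acid or base strong enough to harm the furan, the allylic methyl ether or the lactone.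

**Compound list**
1 | (2E,6E)-farnesol | OC/C=C(C)/CC/C=C(C)/CCC=C(C)C | starting material
2 | (2E,6E)-farnesyl acetate | CC(=O)OC/C=C(C)/CC/C=C(C)/CCC=C(C)C | intermediate
3 | (2E,6E)-10-bromo-11-hydroxy-3,7,11-trimethyldodeca-2,6-dien-1-yl acetate (racemic at C10) | CC(=O)OC/C=C(C)/CC/C=C(C)/CCC(Br)C(C)(C)O | intermediate
4 | (2E,6E)-10,11-epoxy-3,7,11-trimethyldodeca-2,6-dien-1-ol (racemic) | OC/C=C(C)/CC/C=C(C)/CCC1OC1(C)C | intermediate
5 | (2E,6E)-10,11-epoxy-3,7,11-trimethyldodeca-2,6-dien-1-yl acetate (racemic) | CC(=O)OC/C=C(C)/CC/C=C(C)/CCC1OC1(C)C | intermediate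
6 | (2E,6E)-10,11-dihydroxy-3,7,11-trimethyldodeca-2,6-dien-1-yl acetate (racemic; not isolated) | CC(=O)OC/C=C(C)/CC/C=C(C)/CCC(O)C(C)(C)O | intermediate
7 | (2E,6E)-3,7-dimethyl-10-oxodeca-2,6-dien-1-yl acetate | CC(=O)OC/C=C(C)/CC/C=C(C)/CCC=O | intermediate
8 | (4E,8E)-10-acetoxy-4,8-dimethyldeca-4,8-dienoic acid | CC(=O)OC/C=C(C)/CC/C=C(C)/CCC(=O)O | intermediate
9 | methyl (4E,8E)-10-acetoxy-4,8-dimethyldeca-4,8-dienoate | CC(=O)OC/C=C(C)/CC/C=C(C)/CCC(=O)OC | intermediate
10 | methyl 3-[(2R,3R)-3-[(3E)-5-acetoxy-3-methylpent-3-en-1-yl]-2-methyloxiran-2-yl]propanoate | CC(=O)OC/C=C(C)/CC[C@H]1O[C@]1(C)CCC(=O)OC | intermediate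
11 | (5S)-5-[(1R,4E)-6-acetoxy-1-hydroxy-4-methylhex-4-en-1-yl]-5-methyloxolan-2-one | CC(=O)OC/C=C(C)/CC[C@@H](O)[C@]1(C)CCC(=O)O1 | intermediate
12 | (5S)-5-[(1R,4E)-6-acetoxy-1-(tert-butyldimethylsilyloxy)-4-methylhex-4-en-1-yl]-5-methyloxolan-2-one | CC(=O)OC/C=C(C)/CC[C@@H](O[Si](C)(C)C(C)(C)C)[C@]1(C)CCC(=O)O1 | intermediate
13 | (5S)-5-[(1R,4E)-1-(tert-butyldimethylsilyloxy)-6-hydroxy-4-methylhex-4-en-1-yl]-5-methyloxolan-2-one | OC/C=C(C)/CC[C@@H](O[Si](C)(C)C(C)(C)C)[C@]1(C)CCC(=O)O1 | intermediate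
14 | (2E,6R)-6-(tert-butyldimethylsilyloxy)-3-methyl-6-[(2S)-2-methyl-5-oxooxolan-2-yl]hex-2-enal | O=C/C=C(C)/CC[C@@H](O[Si](C)(C)C(C)(C)C)[C@]1(C)CCC(=O)O1 | intermediate
15 | ethyl 3-methylbut-2-enoate | CCOC(=O)C=C(C)C | starting material
16 | lithium (1E)-1-ethoxy-3-methylbuta-1,3-dien-1-olate (lithium dienolate of 15; not isolated) | [Li+].CCO/C([O-])=C/C(C)=C | intermediate
17 | tert-butyl{[(1Z)-1-ethoxy-3-methylbuta-1,3-dien-1-yl]oxy}dimethylsilane | CCO/C(O[Si](C)(C)C(C)(C)C)=C/C(C)=C | intermediate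
18 | ethyl (2E,5S,6E,10R)-10-(tert-butyldimethylsilyloxy)-3,7-dimethyl-10-[(2S)-2-methyl-5-oxooxolan-2-yl]-5-(trichlorosilyloxy)deca-2,6-dienoate (not isolated) | Cl[Si](Cl)(Cl)O[C@H](/C=C(\C)CC[C@@H](O[Si](C)(C)C(C)(C)C)[C@]1(C)CCC(=O)O1)C/C(C)=C/C(=O)OCC | intermediate
19 | ethyl (2E,5S,6E,10R)-10-(tert-butyldimethylsilyloxy)-5-hydroxy-3,7-dimethyl-10-[(2S)-2-methyl-5-oxooxolan-2-yl]deca-2,6-dienoate | O[C@H](/C=C(\C)CC[C@@H](O[Si](C)(C)C(C)(C)C)[C@]1(C)CCC(=O)O1)C/C(C)=C/C(=O)OCC | intermediate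
20 | ethyl (2E,5S,6E,10R)-10-(tert-butyldimethylsilyloxy)-5-methoxy-3,7-dimethyl-10-[(2S)-2-methyl-5-oxooxolan-2-yl]deca-2,6-dienoate | CO[C@H](/C=C(\C)CC[C@@H](O[Si](C)(C)C(C)(C)C)[C@]1(C)CCC(=O)O1)C/C(C)=C/C(=O)OCC | intermediate
21 | (2E,5S,6E,10R,11S)-10-(tert-butyldimethylsilyloxy)-5-methoxy-3,7,11-trimethyltetradeca-2,6-diene-1,11,14-triol | CO[C@H](/C=C(\C)CC[C@@H](O[Si](C)(C)C(C)(C)C)[C@](O)(C)CCCO)C/C(C)=C/CO | intermediate
22 | (2E,5S,6E,10R)-10-(tert-butyldimethylsilyloxy)-10-[(2S)-5-hydroxy-2-methyloxolan-2-yl]-5-methoxy-3,7-dimethyldeca-2,6-dienal (lactol, anomer mixture; not isolated) | CO[C@H](/C=C(\C)CC[C@@H](O[Si](C)(C)C(C)(C)C)[C@]1(C)CCC(O)O1)C/C(C)=C/C=O | intermediate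
23 | (2E,5S,6E,10R)-10-(tert-butyldimethylsilyloxy)-5-methoxy-3,7-dimethyl-10-[(2S)-2-methyl-5-oxooxolan-2-yl]deca-2,6-dienal | CO[C@H](/C=C(\C)CC[C@@H](O[Si](C)(C)C(C)(C)C)[C@]1(C)CCC(=O)O1)C/C(C)=C/C=O | intermediate
24 | (5S)-5-[(1R,4E,6S,8E)-1-(tert-butyldimethylsilyloxy)-10-hydroxy-6-methoxy-4,8-dimethyldeca-4,8-dien-1-yl]-5-methyloxolan-2-one | CO[C@H](/C=C(\C)CC[C@@H](O[Si](C)(C)C(C)(C)C)[C@]1(C)CCC(=O)O1)C/C(C)=C/CO | intermediate
25 | (5S)-5-[(1R,4E,6S,8E)-10-bromo-1-(tert-butyldimethylsilyloxy)-6-methoxy-4,8-dimethyldeca-4,8-dien-1-yl]-5-methyloxolan-2-one | CO[C@H](/C=C(\C)CC[C@@H](O[Si](C)(C)C(C)(C)C)[C@]1(C)CCC(=O)O1)C/C(C)=C/CBr | intermediate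
26 | furan-3-ylmethanol | OCc1ccoc1 | starting material
27 | furan-3-ylmethyl methanesulfonate (not isolated) | CS(=O)(=O)OCc1ccoc1 | intermediate
28 | 3-(chloromethyl)furan | ClCc1ccoc1 | intermediate
29 | furan-3-ylmethylmagnesium chloride (not isolated) | Cl[Mg]Cc1ccoc1 | intermediate
30 | (5S)-5-[(1R,4E,6S,8E)-1-(tert-butyldimethylsilyloxy)-11-(furan-3-yl)-6-methoxy-4,8-dimethylundeca-4,8-dien-1-yl]-5-methyloxolan-2-one | CO[C@H](/C=C(\C)CC[C@@H](O[Si](C)(C)C(C)(C)C)[C@]1(C)CCC(=O)O1)C/C(C)=C/CCc1ccoc1 | intermediate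
31 | (5S)-5-[(1R,4E,6S,8E)-11-(furan-3-yl)-1-hydroxy-6-methoxy-4,8-dimethylundeca-4,8-dien-1-yl]-5-methyloxolan-2-one | CO[C@H](/C=C(\C)CC[C@@H](O)[C@]1(C)CCC(=O)O1)C/C(C)=C/CCc1ccoc1 | target

**Totals and risks**

Total step count: 22. Longest linear sequence: 20 steps (1–12, 14–19, 21, 22); steps 13 and 20 are one-step side branches.

Risk 1, step 9 (acid-mediated lactonisation of the epoxy ester: possible Meinwald rearrangement, 6-endo opening or incomplete inversion). The fallback sets out from 10 and comes back at 13. Saponification of 10 with LiOH in THF/H2O cleaves both the methyl ester and the acetate and gives the epoxy acid 3-[(2R,3R)-3-[(3E)-5-hydroxy-3-methylpent-3-en-1-yl]-2-methyloxiran-2-yl]propanoic acid F1. On acidification to pH 3–4 the free carboxylic acid itself opens the epoxide 5-exo with inversion and gives the diol lactone (5S)-5-[(1R,4E)-1,6-dihydroxy-4-methylhex-4-en-1-yl]-5-methyloxolan-2-one F2. Silylation of both hydroxyls with TBSOTf and 2,6-lutidine gives (5S)-5-[(1R,4E)-1,6-bis(tert-butyldimethylsilyloxy)-4-methylhex-4-en-1-yl]-5-methyloxolan-2-one F3. PPTS in MeOH then removes only the primary allylic silyl group and returns 13.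

Risk 2, step 14 (catalyst-controlled vinylogous aldol on a β,β-disubstituted enal: enantioselectivity and rate are untested on this substrate). The fallback sets out from 14 and 17 and comes back at 19. The aldol is run with BF3·OEt2 in CH2Cl2 at −78 °C without facial control and gives 19 together with its C5 epimer ethyl (2E,5R,6E,10R)-10-(tert-butyldimethylsilyloxy)-5-hydroxy-3,7-dimethyl-10-[(2S)-2-methyl-5-oxooxolan-2-yl]deca-2,6-dienoate F4. Dess–Martin oxidation of the mixture (NaHCO3 buffer) converges both epimers on the ketone ethyl (2E,6E,10R)-10-(tert-butyldimethylsilyloxy)-3,7-dimethyl-10-[(2S)-2-methyl-5-oxooxolan-2-yl]-5-oxodeca-2,6-dienoate F5. Reduction with (R)-2-methyl-CBS-oxazaborolidine and catecholborane at −78 °C (alkenyl group as the large substituent) then sets 5S and returns 19.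

Risk 3, step 21 (Grignard coupling in the presence of the lactone; SN2 versus SN2′ and Wurtz dimerisation of the furylmethyl reagent). The fallback sets out from 21 and comes back at 30, moving the coupling ahead of lactone re-closure so that no electrophilic carbonyl is present. Corey–Kim chlorination of 21 (NCS, Me2S, CH2Cl2, −30 to 0 °C), which converts only the allylic hydroxyl, gives (4S,5R,8E,10S,12E)-5-(tert-butyldimethylsilyloxy)-14-chloro-10-methoxy-4,8,12-trimethyltetradeca-8,12-diene-1,4-diol F6. Coupling with 29 (4 equiv, two of them consumed by the free hydroxyls) and Li2CuCl4 (5 mol%) in THF at −10 to 0 °C gives (4S,5R,8E,10S,12E)-5-(tert-butyldimethylsilyloxy)-15-(furan-3-yl)-10-methoxy-4,8,12-trimethylpentadeca-8,12-diene-1,4-diol F7. Oxidative lactonisation of the 1,4-diol with (n-Pr4N)RuO4 (8 mol%), NMO and 4 Å molecular sieves in CH2Cl2, conditions that tolerate furans, returns 30.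

**Further compounds**
F1 | step 9 | 3-[(2R,3R)-3-[(3E)-5-hydroxy-3-methylpent-3-en-1-yl]-2-methyloxiran-2-yl]propanoic acid | OC/C=C(C)/CC[C@H]1O[C@]1(C)CCC(=O)O
F2 | step 9 | (5S)-5-[(1R,4E)-1,6-dihydroxy-4-methylhex-4-en-1-yl]-5-methyloxolan-2-one | OC/C=C(C)/CC[C@@H](O)[C@]1(C)CCC(=O)O1
F3 | step 9 | (5S)-5-[(1R,4E)-1,6-bis(tert-butyldimethylsilyloxy)-4-methylhex-4-en-1-yl]-5-methyloxolan-2-one | CC(C)(C)[Si](C)(C)OC/C=C(C)/CC[C@@H](O[Si](C)(C)C(C)(C)C)[C@]1(C)CCC(=O)O1
F4 | step 14 | ethyl (2E,5R,6E,10R)-10-(tert-butyldimethylsilyloxy)-5-hydroxy-3,7-dimethyl-10-[(2S)-2-methyl-5-oxooxolan-2-yl]deca-2,6-dienoate | O[C@@H](/C=C(\C)CC[C@@H](O[Si](C)(C)C(C)(C)C)[C@]1(C)CCC(=O)O1)C/C(C)=C/C(=O)OCC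
F5 | step 14 | ethyl (2E,6E,10R)-10-(tert-butyldimethylsilyloxy)-3,7-dimethyl-10-[(2S)-2-methyl-5-oxooxolan-2-yl]-5-oxodeca-2,6-dienoate | O=C(/C=C(\C)CC[C@@H](O[Si](C)(C)C(C)(C)C)[C@]1(C)CCC(=O)O1)C/C(C)=C/C(=O)OCC
F6 | step 21 | (4S,5R,8E,10S,12E)-5-(tert-butyldimethylsilyloxy)-14-chloro-10-methoxy-4,8,12-trimethyltetradeca-8,12-diene-1,4-diol | CO[C@H](/C=C(\C)CC[C@@H](O[Si](C)(C)C(C)(C)C)[C@](O)(C)CCCO)C/C(C)=C/CCl
F7 | step 21 | (4S,5R,8E,10S,12E)-5-(tert-butyldimethylsilyloxy)-15-(furan-3-yl)-10-methoxy-4,8,12-trimethylpentadeca-8,12-diene-1,4-diol | CO[C@H](/C=C(\C)CC[C@@H](O[Si](C)(C)C(C)(C)C)[C@](O)(C)CCCO)C/C(C)=C/CCc1ccoc1
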